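Labels used for every compound: C1 = CH α to the C11 ketone, C2 = quaternary C–CH3, C3 = senecioate carbon, C4 = CH2, C5 = isovalerate carbon, C6 = CMe2, C7 = CH bonded to C1, C6 and C8, C8 = CH bonded to C2, C7 and C9, C9=C10 = alkene.
Cuts: both esters, then the cyclobutane bond C1–C7. This leaves a cis-fused bicyclo[5.4.0]undecene whose cyclohexene (C1, C2, C8, C9, C10, C11), with quaternary C2 at the fusion and the C9=C10 alkene, is the Diels–Alder retron of a C8=C9–C10=C11 diene and the isopropenyl ketone C1=C2–C3(=O); C2–C8 and C1–C11 are cut next.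
The acyclic trienone is cut at C4–C5 (aldol), C10=C11 and C8=C9 (two Wittig reactions) back to (R)-pantolactone, which supplies C5–C8.
Forward: the chain is joined linearly, the six- and seven-membered rings close together in the cycloaddition, and the four-membered ring closes last by attack of the C1 enolate on C7.
Stereochemistry: C7 from pantolactone; C5 from a reagent-controlled boron aldol; C8 and C2 from C7 (allylic 1,3-strain) and an endo transition state; C3 from C5 by internal hydride delivery; C1 and the final C7 configuration by SN2 inversion in the cage.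
Remark: C11 passes through the cycloaddition as CH2 and is oxidised afterwards, since an oxygen substituent on that diene terminus would oppose the orientation the tether enforces and the corresponding dienol ether cannot be made regiocleanly.

Key step: step 10

Step 1
Reactants: 1 (R)-pantolactone
Product: 2 (2R)-3,3-dimethylbutane-1,2,4-triol
Conditions: LiAlH4, THF, 0 °C → reflux; aq. NaOH work-up
Reagents that add atoms: none
Why: Hydride reduction of the lactone gives the triol, and the C7 carbinol centre is not involved.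

Step 2
Reactants: 2 (2R)-3,3-dimethylbutane-1,2,4-triol
Product: 3 [(2R,4R)-2-(4-methoxyphenyl)-5,5-dimethyl-1,3-dioxan-4-yl]methanol
Conditions: 4-MeOC6H4CH(OMe)2, camphorsulfonic acid (cat.), CH2Cl2, rt
Reagents that add atoms: 4-methoxybenzaldehyde dimethyl acetal COC(OC)c1ccc(OC)cc1
Why: Acid-catalysed transacetalisation under thermodynamic control should close the 5,5-dimethyl-1,3-dioxane across O5 and O7 (aryl and CH2OH both equatorial, gem-dimethyl effect) rather than the dioxolane, leaving only the C8 hydroxyl free.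

Step 3
Reactants: 3 [(2R,4R)-2-(4-methoxyphenyl)-5,5-dimethyl-1,3-dioxan-4-yl]methanol
Product: 4 (2R,4R)-2-(4-methoxyphenyl)-5,5-dimethyl-1,3-dioxane-4-carbaldehyde
Conditions: (COCl)2, DMSO, CH2Cl2, −78 °C; i-Pr2NEt, −78 → 0 °C
Reagents that add atoms: none
Why: Swern oxidation gives the α-alkoxy aldehyde without over-oxidation, and the hindered amine base and the quaternary neighbour should prevent epimerisation at C7.

Step 4
Reactants: 4 (2R,4R)-2-(4-methoxyphenyl)-5,5-dimethyl-1,3-dioxane-4-carbaldehyde; 5 2-(triphenylphosphoranylidene)propanal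
Product: 6 (2E)-3-[(2R,4S)-2-(4-methoxyphenyl)-5,5-dimethyl-1,3-dioxan-4-yl]-2-methylprop-2-enal
Conditions: toluene, 100 °C
Reagents that add atoms: none
Why: Wittig olefination with a formyl-stabilised ylide is reliably (E)-selective, so C7 ends trans to C10 and cis to the C9 methyl, the geometry the later diene terminus needs, and no base is present that could epimerise C7.

Step 5
Reactants: 6 (2E)-3-[(2R,4S)-2-(4-methoxyphenyl)-5,5-dimethyl-1,3-dioxan-4-yl]-2-methylprop-2-enal
Product: 7 (2R,4S)-2-(4-methoxyphenyl)-5,5-dimethyl-4-[(1E)-2-methylbuta-1,3-dien-1-yl]-1,3-dioxane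
Conditions: Ph3PCH3Br, t-BuOK, THF, 0 °C
Reagents that add atoms: methyltriphenylphosphonium bromide C[P+](c1ccccc1)(c1ccccc1)c1ccccc1.[Br-]
Why: Wittig methylenation of the enal completes the (E)-1,3-diene C8=C9–C10=C11 without touching the trisubstituted alkene or the acetal.

Step 6
Reactants: 7 (2R,4S)-2-(4-methoxyphenyl)-5,5-dimethyl-4-[(1E)-2-methylbuta-1,3-dien-1-yl]-1,3-dioxane
Product: 8 (3S,4E)-3-[(4-methoxyphenyl)methoxy]-2,2,5-trimethylhepta-4,6-dien-1-ol
Conditions: i-Bu2AlH (3 equiv), CH2Cl2, −78 → 0 °C; aq. potassium sodium tartrate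
Reagents that add atoms: none
Why: Reductive opening of the 4-methoxybenzylidene acetal: aluminium binds the less hindered primary O5 and hydride goes to the acetal carbon, so the PMB group stays on the secondary O7 and the C5 hydroxyl is set free.

Step 7
Reactants: 8 (3S,4E)-3-[(4-methoxyphenyl)methoxy]-2,2,5-trimethylhepta-4,6-dien-1-ol
Product: 9 (3S,4E)-3-[(4-methoxyphenyl)methoxy]-2,2,5-trimethylhepta-4,6-dienal
Conditions: (COCl)2, DMSO, CH2Cl2, −78 °C; i-Pr2NEt, −78 → 0 °C
Reagents that add atoms: none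
Why: Swern oxidation of the neopentyl alcohol gives a non-enolisable aldehyde, and the diene and the PMB ether are inert to it.

Step 8
Reactants: 9 (3S,4E)-3-[(4-methoxyphenyl)methoxy]-2,2,5-trimethylhepta-4,6-dienal; 10 3-methylbut-3-en-2-one
Product: 12 (5R,7S,8E)-5-hydroxy-7-[(4-methoxyphenyl)methoxy]-2,6,6,9-tetramethylundeca-1,8,10-trien-3-one, via boron enolate 11 (not isolated)
Conditions: 10, (−)-Ipc2BCl, Et3N, Et2O, 0 °C; then 9, −78 → −20 °C; then MeOH, pH 7 buffer, H2O2, 0 °C
Reagents that add atoms: none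
Why: Paterson boron aldol reaction: the (−)-Ipc2B enolate of the methyl ketone should add through a cyclic boron transition state to the Re face of the aldehyde (reagent control, the β-alkoxy centre having little influence in boron aldols), which sets 5R, and any 5-epimer is a diastereomer that should be removable by chromatography.

Step 9
Reactants: 12 (5R,7S,8E)-5-hydroxy-7-[(4-methoxyphenyl)methoxy]-2,6,6,9-tetramethylundeca-1,8,10-trien-3-one
Product: 13 (5R,7S,8E)-5-[(tert-butyldimethylsilyl)oxy]-7-[(4-methoxyphenyl)methoxy]-2,6,6,9-tetramethylundeca-1,8,10-trien-3-one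
Conditions: TBSOTf, 2,6-lutidine, CH2Cl2, −78 °C
Reagents that add atoms: tert-butyldimethylsilyl trifluoromethanesulfonate CC(C)(C)[Si](C)(C)OS(=O)(=O)C(F)(F)F
Why: Silylation with the triflate and 2,6-lutidine protects O5 at low temperature and blocks retro-aldol and dehydration pathways during the thermal step.

Step 10
Reactants: 13 (5R,7S,8E)-5-[(tert-butyldimethylsilyl)oxy]-7-[(4-methoxyphenyl)methoxy]-2,6,6,9-tetramethylundeca-1,8,10-trien-3-one
Product: 14 (2S,5R,7S,8R)-5-(tert-butyldimethylsilyloxy)-7-(4-methoxybenzyloxy)-2,6,6,9-tetramethyl-cis-bicyclo[5.4.0]undec-9-en-3-one (plan labels; fusion atoms C2 and C8)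
Conditions: BHT (cat.), toluene (0.01 M), 150 °C, sealed tube
Reagents that add atoms: none
Why: Concerted but asynchronous suprafacial [4+2] cycloaddition of the (E)-diene C8=C9–C10=C11 to the ketone-activated alkene C1=C2, forming C1–C11 and C2–C8; the closest known reaction type is the thermal type 1 intramolecular Diels–Alder reaction of 1,8,10-undecatrien-3-ones, which gives cis-fused bicyclo[5.4.0]undecenones, quaternary fusion carbons included. The cyclohexene (C1, C2, C8, C9, C10, C11) closes as the cycloaddition ring itself, and the cycloheptanone (C2 to C8) closes in the fused mode through the same C2–C8 bond, because the five-atom tether C3–C7 joins the diene terminus C8 to the carbonyl-bearing dienophile carbon C2 and cannot span the bridged alternative. C8 is set by C7: allylic 1,3-strain with the cis C9 methyl holds the C7–H bond in the diene plane, C6 carries the dienophile to one face and the PMB ether lies on the other, so O7 and the new C8–H end cis, with O7 pointing away from C1. C2 is set by the endo position of the tether carbonyl, which places the flat C3=O under the diene and the C2 methyl outside, away from the C9 methyl, and so gives the cis ring fusion. The step needs one diene face and endo over exo selectivity; the fixed (E)-C8=C9 geometry and the C7 centre secure the first, while carbonyl activation within the tether and the gem-dimethyl group at C6 (reactive-rotamer effect) secure the rate and support the second, and the absence of a Lewis acid keeps the dienylic PMB ether intact.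

Step 11
Reactants: 14 (2S,5R,7S,8R)-5-(tert-butyldimethylsilyloxy)-7-(4-methoxybenzyloxy)-2,6,6,9-tetramethyl-cis-bicyclo[5.4.0]undec-9-en-3-one
Product: 15 (2S,5R,7S,8R)-5-hydroxy-7-(4-methoxybenzyloxy)-2,6,6,9-tetramethyl-cis-bicyclo[5.4.0]undec-9-en-3-one
Conditions: HF·pyridine, pyridine, THF, 0 °C → rt
Reagents that add atoms: none
Why: Fluoride-mediated desilylation under buffered acidic conditions frees the C5 hydroxyl without retro-aldol opening or β-elimination and leaves the PMB ether intact.

Step 12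
Reactants: 15 (2S,5R,7S,8R)-5-hydroxy-7-(4-methoxybenzyloxy)-2,6,6,9-tetramethyl-cis-bicyclo[5.4.0]undec-9-en-3-one; 16 3-methylbutanal
Product: 17 (2S,3R,5R,7S,8R)-3-hydroxy-7-(4-methoxybenzyloxy)-2,6,6,9-tetramethyl-cis-bicyclo[5.4.0]undec-9-en-5-yl 3-methylbutanoate
Conditions: 16 (5 equiv), SmI2 (0.3 equiv), THF, −10 °C
Reagents that add atoms: none
Why: Evans–Tishchenko reduction: the C5 hydroxyl forms a samarium-bound hemiacetal with 16 whose C–H is delivered to C3 through a bridged six-membered transition state on the face syn to O5 (the geometry of hydroxyl-directed reductions of cyclic β-hydroxy ketones), which sets the 3R carbinol trans to O5 and leaves the isovalerate on O5 in the same operation.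

Step 13
Reactants: 17 (2S,3R,5R,7S,8R)-3-hydroxy-7-(4-methoxybenzyloxy)-2,6,6,9-tetramethyl-cis-bicyclo[5.4.0]undec-9-en-5-yl 3-methylbutanoate
Product: 18 (2S,3R,5R,7S,8R)-7-(4-methoxybenzyloxy)-2,6,6,9-tetramethyl-3-(triethylsilyloxy)-cis-bicyclo[5.4.0]undec-9-en-5-yl 3-methylbutanoate
Conditions: Et3SiOTf, 2,6-lutidine, CH2Cl2, −78 → 0 °C
Reagents that add atoms: triethylsilyl trifluoromethanesulfonate CC[Si](CC)(CC)OS(=O)(=O)C(F)(F)F
Why: Silylation of the hindered C3 alcohol with the triflate masks O3, which as an alkoxide or as an ester would compete with C1 for C7 or invite acyl transfer in the ring closure.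

Step 14
Reactants: 18 (2S,3R,5R,7S,8R)-7-(4-methoxybenzyloxy)-2,6,6,9-tetramethyl-3-(triethylsilyloxy)-cis-bicyclo[5.4.0]undec-9-en-5-yl 3-methylbutanoate
Product: 19 (2S,3R,5R,7S,8R)-7-hydroxy-2,6,6,9-tetramethyl-3-(triethylsilyloxy)-cis-bicyclo[5.4.0]undec-9-en-5-yl 3-methylbutanoate
Conditions: DDQ, CH2Cl2/pH 7 buffer, 0 °C
Reagents that add atoms: none
Why: Oxidative PMB cleavage (hydride abstraction by DDQ, then hydrolysis of the oxocarbenium ion) frees O7, while the silyl ether, the ester and the trisubstituted alkene should survive in buffered medium.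

Step 15
Reactants: 19 (2S,3R,5R,7S,8R)-7-hydroxy-2,6,6,9-tetramethyl-3-(triethylsilyloxy)-cis-bicyclo[5.4.0]undec-9-en-5-yl 3-methylbutanoate
Product: 20 (2S,3R,5R,7S,8R)-7-(methanesulfonyloxy)-2,6,6,9-tetramethyl-3-(triethylsilyloxy)-cis-bicyclo[5.4.0]undec-9-en-5-yl 3-methylbutanoate
Conditions: MsCl, Et3N, CH2Cl2, 0 °C
Reagents that add atoms: methanesulfonyl chloride CS(=O)(=O)Cl
Why: Mesylation through sulfene tolerates the hindered secondary alcohol and proceeds with retention at C7, which places the leaving group anti to the future C1–C7 bond.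

Step 16
Reactants: 20 (2S,3R,5R,7S,8R)-7-(methanesulfonyloxy)-2,6,6,9-tetramethyl-3-(triethylsilyloxy)-cis-bicyclo[5.4.0]undec-9-en-5-yl 3-methylbutanoate
Product: 21 (2S,3R,5R,7S,8R)-7-(methanesulfonyloxy)-2,6,6,9-tetramethyl-11-oxo-3-(triethylsilyloxy)-cis-bicyclo[5.4.0]undec-9-en-5-yl 3-methylbutanoate
Conditions: Rh2(cap)4 (cap = caprolactamate, 1 mol %), t-BuOOH (70% in water, 8 equiv), ClCH2CH2Cl, 40 °C
Reagents that add atoms: tert-butyl hydroperoxide CC(C)(C)OO
Why: Allylic C–H oxidation by tert-butylperoxyl radicals: abstraction at the unhindered C11 methylene gives the allyl radical with its tertiary terminus at C9, so the CH2 next to the CH= carbon of the trisubstituted cyclohexene becomes the enone carbonyl, the pattern known for steroidal 5-enes (7-ketones) and for α-pinene (verbenone).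

Step 17
Reactants: 21 (2S,3R,5R,7S,8R)-7-(methanesulfonyloxy)-2,6,6,9-tetramethyl-11-oxo-3-(triethylsilyloxy)-cis-bicyclo[5.4.0]undec-9-en-5-yl 3-methylbutanoate
Product: 23 (1R,2R,3R,5R,7S,8R)-11-oxo-3-(triethylsilyloxy)longipin-9-en-5-yl 3-methylbutanoate (plan labels), via potassium enolate 22 (not isolated)
Conditions: KN(SiMe3)2 (1.1 equiv), THF, −78 → 0 °C
Reagents that add atoms: none
Why: Kinetic α′-deprotonation of the enone at C1 and 4-(enolexo)-exo-tet intramolecular alkylation: the C1 enolate attacks C7 (axial on the cyclohexenone) from the face anti to the mesylate, inverting C7 and fixing C1, a known way of closing bicyclo[3.1.1]heptanones with secondary sulfonates next to quaternary carbons.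

Step 18
Reactants: 23 (1R,2R,3R,5R,7S,8R)-11-oxo-3-(triethylsilyloxy)longipin-9-en-5-yl 3-methylbutanoate
Product: 24 (1R,2R,3R,5R,7S,8R)-3-hydroxy-11-oxolongipin-9-en-5-yl 3-methylbutanoate (plan labels)
Conditions: HF·pyridine, THF, 0 °C → rt
Reagents that add atoms: none
Why: Fluoride-mediated cleavage of the triethylsilyl ether, to which the enone and the ester are stable.

Step 19
Reactants: 24 (1R,2R,3R,5R,7S,8R)-3-hydroxy-11-oxolongipin-9-en-5-yl 3-methylbutanoate; 25 3-methylbut-2-enoyl chloride
Product: 26 CNP0335239.1, (1R,2R,3R,5R,7S,8R)-5-(3-methylbutanoyloxy)-11-oxolongipin-9-en-3-yl 3-methylbut-2-enoate (plan labels)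
Conditions: 25, DMAP, pyridine, CH2Cl2, 0 °C → rt
Reagents that add atoms: none
Why: DMAP-catalysed acylation of the hindered C3 alcohol with the acid chloride, with pyridine as the only base to avoid ketene formation and deconjugation of the 3-methylbut-2-enoyl group, gives the target.

Compound list
1 | (R)-pantolactone | CC1(C)COC(=O)[C@@H]1O | starting material
2 | (2R)-3,3-dimethylbutane-1,2,4-triol | OC[C@H](O)C(C)(C)CO | intermediate
3 | [(2R,4R)-2-(4-methoxyphenyl)-5,5-dimethyl-1,3-dioxan-4-yl]methanol | OC[C@@H]1O[C@H](c2ccc(OC)cc2)OCC1(C)C | intermediate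
4 | (2R,4R)-2-(4-methoxyphenyl)-5,5-dimethyl-1,3-dioxane-4-carbaldehyde | O=C[C@@H]1O[C@H](c2ccc(OC)cc2)OCC1(C)C | intermediate
5 | 2-(triphenylphosphoranylidene)propanal | CC(C=O)=P(c1ccccc1)(c1ccccc1)c1ccccc1 | starting material
6 | (2E)-3-[(2R,4S)-2-(4-methoxyphenyl)-5,5-dimethyl-1,3-dioxan-4-yl]-2-methylprop-2-enal | O=C/C(C)=C/[C@@H]1O[C@H](c2ccc(OC)cc2)OCC1(C)C | intermediate
7 | (2R,4S)-2-(4-methoxyphenyl)-5,5-dimethyl-4-[(1E)-2-methylbuta-1,3-dien-1-yl]-1,3-dioxane | C=C/C(C)=C/[C@@H]1O[C@H](c2ccc(OC)cc2)OCC1(C)C | intermediate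
8 | (3S,4E)-3-[(4-methoxyphenyl)methoxy]-2,2,5-trimethylhepta-4,6-dien-1-ol | OCC(C)(C)[C@@H](OCc1ccc(OC)cc1)/C=C(C)/C=C | intermediate
9 | (3S,4E)-3-[(4-methoxyphenyl)methoxy]-2,2,5-trimethylhepta-4,6-dienal | O=CC(C)(C)[C@@H](OCc1ccc(OC)cc1)/C=C(C)/C=C | intermediate
10 | 3-methylbut-3-en-2-one | CC(=O)C(C)=C | starting material
11 | diisopinocampheylboron enolate of 10 (not isolated) | C=C(C)C(=C)OB([C@@H]1C[C@@H]2C[C@H]([C@H]1C)C2(C)C)[C@@H]1C[C@@H]2C[C@H]([C@H]1C)C2(C)C | intermediate
12 | (5R,7S,8E)-5-hydroxy-7-[(4-methoxyphenyl)methoxy]-2,6,6,9-tetramethylundeca-1,8,10-trien-3-one | C=C(C)C(=O)C[C@@H](O)C(C)(C)[C@@H](OCc1ccc(OC)cc1)/C=C(C)/C=C | intermediate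
13 | (5R,7S,8E)-5-[(tert-butyldimethylsilyl)oxy]-7-[(4-methoxyphenyl)methoxy]-2,6,6,9-tetramethylundeca-1,8,10-trien-3-one (cycloaddition precursor) | C=C(C)C(=O)C[C@@H](O[Si](C)(C)C(C)(C)C)C(C)(C)[C@@H](OCc1ccc(OC)cc1)/C=C(C)/C=C | intermediate
14 | (2S,5R,7S,8R)-5-(tert-butyldimethylsilyloxy)-7-(4-methoxybenzyloxy)-2,6,6,9-tetramethyl-cis-bicyclo[5.4.0]undec-9-en-3-one (plan labels; cycloaddition product) | O=C1C[C@@H](O[Si](C)(C)C(C)(C)C)C(C)(C)[C@@H](OCc2ccc(OC)cc2)[C@@H]3C(C)=CCC[C@@]31C | intermediate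
15 | (2S,5R,7S,8R)-5-hydroxy-7-(4-methoxybenzyloxy)-2,6,6,9-tetramethyl-cis-bicyclo[5.4.0]undec-9-en-3-one | O=C1C[C@@H](O)C(C)(C)[C@@H](OCc2ccc(OC)cc2)[C@@H]3C(C)=CCC[C@@]31C | intermediate
16 | 3-methylbutanal | CC(C)CC=O | starting material
17 | (2S,3R,5R,7S,8R)-3-hydroxy-7-(4-methoxybenzyloxy)-2,6,6,9-tetramethyl-cis-bicyclo[5.4.0]undec-9-en-5-yl 3-methylbutanoate | O[C@@H]1C[C@@H](OC(=O)CC(C)C)C(C)(C)[C@@H](OCc2ccc(OC)cc2)[C@@H]3C(C)=CCC[C@@]31C | intermediate
18 | (2S,3R,5R,7S,8R)-7-(4-methoxybenzyloxy)-2,6,6,9-tetramethyl-3-(triethylsilyloxy)-cis-bicyclo[5.4.0]undec-9-en-5-yl 3-methylbutanoate | CC[Si](CC)(CC)O[C@@H]1C[C@@H](OC(=O)CC(C)C)C(C)(C)[C@@H](OCc2ccc(OC)cc2)[C@@H]3C(C)=CCC[C@@]31C | intermediate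
19 | (2S,3R,5R,7S,8R)-7-hydroxy-2,6,6,9-tetramethyl-3-(triethylsilyloxy)-cis-bicyclo[5.4.0]undec-9-en-5-yl 3-methylbutanoate | CC[Si](CC)(CC)O[C@@H]1C[C@@H](OC(=O)CC(C)C)C(C)(C)[C@@H](O)[C@@H]3C(C)=CCC[C@@]31C | intermediate
20 | (2S,3R,5R,7S,8R)-7-(methanesulfonyloxy)-2,6,6,9-tetramethyl-3-(triethylsilyloxy)-cis-bicyclo[5.4.0]undec-9-en-5-yl 3-methylbutanoate | CC[Si](CC)(CC)O[C@@H]1C[C@@H](OC(=O)CC(C)C)C(C)(C)[C@@H](OS(C)(=O)=O)[C@@H]3C(C)=CCC[C@@]31C | intermediate
21 | (2S,3R,5R,7S,8R)-7-(methanesulfonyloxy)-2,6,6,9-tetramethyl-11-oxo-3-(triethylsilyloxy)-cis-bicyclo[5.4.0]undec-9-en-5-yl 3-methylbutanoate | CC[Si](CC)(CC)O[C@@H]1C[C@@H](OC(=O)CC(C)C)C(C)(C)[C@@H](OS(C)(=O)=O)[C@@H]3C(C)=CC(=O)C[C@@]31C | intermediate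
22 | potassium C1 enolate of 21 (not isolated) | CC[Si](CC)(CC)O[C@@H]1C[C@@H](OC(=O)CC(C)C)C(C)(C)[C@@H](OS(C)(=O)=O)[C@@H]3C(C)=CC([O-])=C[C@@]31C.[K+] | intermediate
23 | (1R,2R,3R,5R,7S,8R)-11-oxo-3-(triethylsilyloxy)longipin-9-en-5-yl 3-methylbutanoate (plan labels) | CC[Si](CC)(CC)O[C@@H]1C[C@@H](OC(=O)CC(C)C)C(C)(C)[C@@H]2[C@H]3C(=O)C=C(C)[C@@H]2[C@]31C | intermediate
24 | (1R,2R,3R,5R,7S,8R)-3-hydroxy-11-oxolongipin-9-en-5-yl 3-methylbutanoate (plan labels) | O[C@@H]1C[C@@H](OC(=O)CC(C)C)C(C)(C)[C@@H]2[C@H]3C(=O)C=C(C)[C@@H]2[C@]31C | intermediate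
25 | 3-methylbut-2-enoyl chloride | CC(C)=CC(Cl)=O | starting material
26 | CNP0335239.1, (1R,2R,3R,5R,7S,8R)-5-(3-methylbutanoyloxy)-11-oxolongipin-9-en-3-yl 3-methylbut-2-enoate (plan labels) | CC(C)=CC(=O)O[C@@H]1C[C@@H](OC(=O)CC(C)C)C(C)(C)[C@@H]2[C@H]3C(=O)C=C(C)[C@@H]2[C@]31C | target

Total step count: 19
Longest linear sequence: 19 steps (1 to 26)

Steps most likely to fail

Step 10. The exo transition state may compete and give the trans-fused isomer, or the cycloaddition of the α-methyl enone may be too slow at temperatures the substrate tolerates. The fallback changes from heating the silyl ether to Lewis-acid chelate activation of the unprotected aldol. It sets out from 12: Me2AlCl (2 equiv) in CH2Cl2 at −78 → −20 °C should turn the C5 hydroxyl into an aluminium alkoxide that binds the C3 carbonyl in a six-membered chelate, lower the dienophile LUMO and favour the carbonyl-endo mode at low temperature. Aqueous work-up would give the β-hydroxy ketone directly, so the route is rejoined at 15 with steps 9 and 11 omitted; no new compound is made (F0).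

Step 17. Backside attack at the neopentyl-type C7 may be slow, so that proton transfer to the extended enolate (C8) and loss of methanesulfonate by an E1cB pathway take over. The fallback changes the nucleophile class. It sets out from 21: condensation with H2NNMe2 (AcOH cat., EtOH, 50 °C) should give the N,N-dimethylhydrazone of 21, F1. LiN(i-Pr)2 in THF (−78 → 0 °C) would deprotonate it at C1 to an azaenolate, which is more nucleophilic than the potassium enolate and does not equilibrate to the extended anion, and this should close C1–C7 to the tricyclic N,N-dimethylhydrazone F2. Hydrolysis with CuCl2 in THF/pH 7 buffer would then release the ketone and rejoin the route at 23.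

Step 12. The cyclic β-hydroxy ketone may not reach the bridged hydride-transfer geometry, or the samarium alkoxide may trigger retro-aldol opening of the seven-membered ring. The fallback separates acylation from reduction. It sets out from 15: acylation of O5 with 3-methylbutanoyl chloride (pyridine, DMAP cat., CH2Cl2, 0 °C) gives the keto ester (2S,5R,7S,8R)-7-(4-methoxybenzyloxy)-2,6,6,9-tetramethyl-3-oxo-cis-bicyclo[5.4.0]undec-9-en-5-yl 3-methylbutanoate F3. Its C3 ketone is then reduced under reagent control with (S)-2-methyl-CBS-oxazaborolidine and catecholborane in toluene at −78 °C; with the quaternary C2 as the large and C4H2 as the small substituent, hydride should arrive on the face that gives the 3R alcohol, rejoining the route at 17.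

Further compounds
F0 | step 10 | none | none
F1 | step 17 | N,N-dimethylhydrazone of 21 at C11 | CC[Si](CC)(CC)O[C@@H]1C[C@@H](OC(=O)CC(C)C)C(C)(C)[C@@H](OS(C)(=O)=O)[C@@H]3C(C)=CC(=NN(C)C)C[C@@]31C
F2 | step 17 | N,N-dimethylhydrazone of 23 at C11 | CC[Si](CC)(CC)O[C@@H]1C[C@@H](OC(=O)CC(C)C)C(C)(C)[C@@H]2[C@H]3C(=NN(C)C)C=C(C)[C@@H]2[C@]31C
F3 | step 12 | (2S,5R,7S,8R)-7-(4-methoxybenzyloxy)-2,6,6,9-tetramethyl-3-oxo-cis-bicyclo[5.4.0]undec-9-en-5-yl 3-methylbutanoate | O=C1C[C@@H](OC(=O)CC(C)C)C(C)(C)[C@@H](OCc2ccc(OC)cc2)[C@@H]3C(C)=CCC[C@@]31C
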